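In the two earlier runs the target, counted as a percentage of the charge, does not move with the charge: at 4.00 h it reads 12.2% in red and 12.3% in blue, though the charges differ by a factor of 3.83. You therefore treat the curves as first-order and lay them over the new flask.

| flask | substrate | remark | time |
|---|---|---|---|
| red | 0.12 M | run made earlier |  |
| blue | 0.46 M | run made earlier |  |
| flask | 0.23 M |  | 15 h |

| run | time / h | isomer of the product / % | target / % |
|---|---|---|---|
| red | 2.00 | 24.2 | 20.7 |
| red | 4.00 | 27.3 | 12.2 |
| red | 6.00 | 28.1 | 7.2 |
| red | 8.00 | 29.4 | 4.7 |
| red | 10.0 | 29.2 | 2.8 |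
| red | 12.0 | 30.0 | 1.0 |
| red | 15.0 | 29.6 | 0.5 |
| blue | 0.833 | 23.4 | 28.5 |
| blue | 2.50 | 25.8 | 18.2 |
| blue | 4.00 | 26.6 | 12.3 |
| blue | 6.00 | 28.5 | 6.8 |
| blue | 10.0 | 29.7 | 2.8 |
| blue | 12.0 | 29.0 | 1.8 |
| blue | 15.0 | 30.0 | 0 |

(scatter of a reading: 0.5 percentage points)

- steps that have been proposed: substrate -> target; third conformer -> third product; substrate <-> other conformer; other conformer <-> third conformer; other conformer -> isomer of the product; target -> over-reaction product; other conformer -> decomposition product; other conformer <-> dormant form

* share of isomer of the product in isomer of the product plus target at 10 s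
* share of isomer of the product in isomer of the product plus target at 15 h
* which of isomer of the product and target there is more of at 15 h

The bench rule for a falling tail is to count turnovers. Read from red between 2.00 h and 8.00 h, the logarithmic fall per hour of the target's tail, k_d, is 0.247 h⁻¹, and N = k_d t turnovers cut a reading by e^(-N). From 8.00 h to 15 h, N is 1.73, so your reckoning leaves 0.834% of target in the flask. The isomer of the product ends near 29.8% in the runs, which puts it ahead with a share of 97.3%.

The rule stops at the earliest reading. The early time 10 s is 0.00333 of the blue run's first time, 0.833 h, and k_d counts 6.86 × 10⁻⁴ turnovers over that time. You therefore commit to no figure for the share at that time.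

The forecast gave 36% and 97.4%, with isomer of the product ahead, and said of the early share: “The runs cannot resolve this”. The flask gives 3.64% and 97.7%, with isomer of the product ahead, at 30.2% against 0.722%.

    substrate → target (k = 0.00140 s⁻¹)
    third conformer → third product (k = 9.10 × 10⁻⁴ s⁻¹)
    substrate ⇌ other conformer (K = 2.20, k = 0.0230 s⁻¹)
    other conformer ⇌ third conformer (K = 1.90, k = 4.60 × 10⁻⁴ s⁻¹)
    other conformer → isomer of the product (k = 4.60 × 10⁻⁴ s⁻¹)
    target → over-reaction product (k = 9.80 × 10⁻⁵ s⁻¹)
    other conformer → decomposition product (k = 1.30 × 10⁻⁶ s⁻¹)
    other conformer ⇌ dormant form (K = 5.30, k = 4.60 × 10⁻⁴ s⁻¹)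

Up to 10 s the flask's step from substrate to other conformer counts 0.230 of a turnover on its constant. The next step, from other conformer to isomer of the product, counts 0.00460 on its own constant, against 0.0140 for substrate to target. On the tail, k_d carries the flask's 4.82% of target at 7.50 h to 0.756% at 15 h, beside the 0.722% that stands there. The neighbour charged with 0.58 M holds 0.722% of target at 15.0 h, a share of 97.7%.

The data are simulated for substances that don't exist.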